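**Retrosynthetic overview**
1. Tetralin numbering is used: C1 bears ring C (catechol), C2 and C3 bear the CH2OH groups, C4 is the CH2, and C4a/C8a are the fusion carbons of ring A (dimethoxy ring). Rings A and C are bought. A temporary cyclopropane is made first and ring B is the only target ring that is built, last.
2. Target 18 comes from the all-trans ester 16 by ester reduction and global debenzylation. Ester 16 comes from the tetralin-2,2-diester 14 by loss of one CO2Me and equilibration at C2.
3. Key disconnection: ring B of 14 is cut at C4a–C4 and at C1–C2. This gives the ortho-bromo benzhydryl methyl ether 10 (unit C4a–C8a–C1) and the cyclopropane-1,1-diester 5 (unit C4–C3–C2), a formal [3+3] annulation.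
4. Enabling feature: in ring B the plain CH2 (C4) and the CH2OH-bearing C2 (a latent malonate carbon) stand 1,3 across C3, which is the pattern left when a nucleophile opens an acceptor-activated cyclopropane. Facing them are C4a (ring A carbon para to the 7-OMe, addressable as an aryl metal) and C1 (doubly benzylic, para to the 6-OMe of ring A and to the 4'-oxygen of ring C, hence a very stable cation).
5. Diester 5 comes from chiral-pool diol 1 (cyclic sulfate plus malonate, which sets C3), and ether 10 comes from aryl bromide 6 and aldehyde 7. Stereochemical relay: C3 controls C1 in the ring closure, and C2 follows by equilibration to the all-equatorial isomer.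

Key step: step 4

Remark: compounds 1, 4, 6 and 7 are taken as commercially available. The carbinol centre of 10 is left racemic because it is erased on ionisation in step 4.

**Step 1**
Reactants: 1 (R)-3-(benzyloxy)propane-1,2-diol
Product: 3 (4S)-4-[(benzyloxy)methyl]-1,3,2-dioxathiolane 2,2-dioxide, via cyclic sulfite 2 (not isolated)
Conditions: SOCl2, CH2Cl2, reflux; then RuCl3·xH2O (cat.), NaIO4, MeCN–H2O, 0 °C
Reagents that add atoms: thionyl chloride O=S(Cl)Cl; sodium periodate [Na+].[O-]I(=O)(=O)=O
Why: Cyclic sulfate synthesis (sulfite formation, then RuO4-catalysed oxidation at sulfur) turns the 1,2-diol into a double electrophile without breaking a C–O bond, so the stereocentre is carried over unchanged and the short, cold oxidation spares the benzyl ether.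

**Step 2**
Reactants: 3 cyclic sulfate; 4 dimethyl malonate
Product: 5 dimethyl (2R)-2-[(benzyloxy)methyl]cyclopropane-1,1-dicarboxylate
Conditions: NaH (2.2 equiv), DME, 0 °C → reflux
Reagents that add atoms: none
Why: Double alkylation of malonate with a 1,2-cyclic sulfate, in which the first anion opens the sulfate by SN2 at the primary carbon and the second anion closes the three-membered ring by 3-exo-tet SN2 at the secondary carbon with inversion, which sets the future C3 as R.

**Step 3**
Reactants: 6 4-bromo-1,2-bis(benzyloxy)benzene; 7 2-bromo-4,5-dimethoxybenzaldehyde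
Product: 10 1-{[3,4-bis(benzyloxy)phenyl](methoxy)methyl}-2-bromo-4,5-dimethoxybenzene (racemic), via aryllithium 8 (not isolated), via lithium alkoxide 9 (not isolated)
Conditions: 6, n-BuLi, THF, −78 °C; 7, −78 °C; then MeI, DMPU, −78 °C → rt
Reagents that add atoms: iodomethane CI
Why: 1,2-Addition of an aryllithium to an aldehyde followed by Williamson O-methylation of the alkoxide in the same flask, where carbonyl addition outruns bromine–lithium exchange at the bromide of 7 and the new carbinol centre is racemic on purpose.

**Step 4**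
Reactants: 10 ortho-bromo benzhydryl methyl ether; 5 cyclopropane-1,1-diester
Product: 14 dimethyl (1S,3R)-1-[3,4-bis(benzyloxy)phenyl]-3-[(benzyloxy)methyl]-6,7-dimethoxy-3,4-dihydronaphthalene-2,2(1H)-dicarboxylate, via aryllithium 11 (not isolated), via arylmagnesium bromide 12 (not isolated), via magnesium enolate 13 (not isolated)
Conditions: 10, n-BuLi, THF, −78 °C; MgBr2, −78 → −30 °C; CuBr·SMe2 (10 mol %), 5 (1.2 equiv), −30 → 0 °C; then CH2Cl2, TMSOTf (1.3 equiv), −78 → −20 °C
Reagents that add atoms: none
Why: Proposed new method: bromine–lithium exchange and transmetalation give 12, whose copper-catalysed SN2-type homoconjugate addition to the unsubstituted CH2 of 5 breaks the strained bond to the malonate carbon, makes C4a–C4 and stores the charge as enolate 13, after which TMSOTf silylates the enolate and abstracts the benzhydryl methoxy group so that the doubly benzylic C1 cation is captured by C2. The closest known reaction types are the copper-catalysed Grignard opening of cyclopropane-1,1-dicarboxylates and the Lewis-acid-mediated SN1 alkylation of ketene silyl acetals with diarylmethyl ethers (Mukaiyama type), and what is new is their union into one anion-then-cation [3+3] annulation on an ortho-metalated benzhydryl ether. Ring B, the only ring closed, forms in a 6-(enolexo)-exo-trig mode when the cation is counted in its ring C quinoid form. C3 is not touched and keeps the configuration of 5, and it sets C1 through a chair-like transition state in which CH2OBn is equatorial and the planar cation holds ring C on its outer side, away from the ortho CH2 (allylic strain), so that ring C should end pseudo-equatorial and cis to the C3 substituent, while C2 with two equal esters is not stereogenic. The step needs attack at the CH2 and not at the substituted ring carbon (secured by steric hindrance and the inductive pull of CH2OBn), one defined carbon of ring A (secured by the bromine brought in with 7), and no contact between aryl metal and cation (secured by the methyl ether, which stays inert until TMSOTf is added to the fully consumed aryl metal).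

**Step 5**
Reactants: 14 tetralin-2,2-diester
Product: 15 methyl (1S,3R)-1-[3,4-bis(benzyloxy)phenyl]-3-[(benzyloxy)methyl]-6,7-dimethoxy-1,2,3,4-tetrahydronaphthalene-2-carboxylate (C2 epimer mixture)
Conditions: LiCl, H2O, DMSO, 160 °C
Reagents that add atoms: none
Why: Krapcho dealkoxycarbonylation, in which chloride demethylates one geminal ester, CO2 is lost and the ester enolate is protonated without control, so C2 arises as an epimer mixture while C1 and C3, which carry no acidic hydrogen, are untouched.

**Step 6**
Reactants: 15 C2 epimer mixture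
Product: 16 methyl (1S,2R,3R)-1-[3,4-bis(benzyloxy)phenyl]-3-[(benzyloxy)methyl]-6,7-dimethoxy-1,2,3,4-tetrahydronaphthalene-2-carboxylate
Conditions: NaOMe (0.5 equiv), MeOH, reflux
Reagents that add atoms: none
Why: Base-mediated epimerisation under thermodynamic control, in which only C2 is enolisable and reversible deprotonation should drain the axial ester into the isomer with all three ring B substituents equatorial (1,2-trans, 2,3-trans), which sets C2 as R.

**Step 7**
Reactants: 16 all-trans ester
Product: 17 {(1S,2R,3R)-1-[3,4-bis(benzyloxy)phenyl]-3-[(benzyloxy)methyl]-6,7-dimethoxy-1,2,3,4-tetrahydronaphthalen-2-yl}methanol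
Conditions: LiAlH4, THF, 0 °C → rt
Reagents that add atoms: none
Why: Ester reduction with LiAlH4 to the primary alcohol, which removes the acidity at C2 and so locks its configuration while benzyl and methyl ethers are inert.

**Step 8**
Reactants: 17 tribenzyl ether
Product: 18 4-[(1S,2R,3R)-2,3-bis(hydroxymethyl)-6,7-dimethoxy-1,2,3,4-tetrahydronaphthalen-1-yl]benzene-1,2-diol (target)
Conditions: H2 (1 atm), Pd/C, MeOH–EtOAc, rt, exclusion of air on work-up
Reagents that add atoms: none
Why: Catalytic hydrogenolysis cleaves the three benzyl ethers (two phenolic, one primary alkyl) in one operation, while the methyl ethers, the C–C bonds at the doubly benzylic C1 and all three stereocentres are not affected.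

**Compound list**
1 | (R)-3-(benzyloxy)propane-1,2-diol | OC[C@@H](O)COCc1ccccc1 | starting material
2 | (4S)-4-[(benzyloxy)methyl]-1,3,2-dioxathiolane 2-oxide (both configurations at sulfur) | O1C[C@@H](OS1=O)COCc2ccccc2 | intermediate
3 | (4S)-4-[(benzyloxy)methyl]-1,3,2-dioxathiolane 2,2-dioxide | O1C[C@@H](OS1(=O)=O)COCc2ccccc2 | intermediate
4 | dimethyl malonate | COC(=O)CC(=O)OC | starting material
5 | dimethyl (2R)-2-[(benzyloxy)methyl]cyclopropane-1,1-dicarboxylate | COC(=O)C1(C(=O)OC)C[C@H]1COCc2ccccc2 | intermediate
6 | 4-bromo-1,2-bis(benzyloxy)benzene | Brc1ccc(OCc2ccccc2)c(OCc2ccccc2)c1 | starting material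
7 | 2-bromo-4,5-dimethoxybenzaldehyde | COc1cc(Br)c(C=O)cc1OC | starting material
8 | [3,4-bis(benzyloxy)phenyl]lithium | [Li]c1ccc(OCc2ccccc2)c(OCc2ccccc2)c1 | intermediate
9 | lithium [3,4-bis(benzyloxy)phenyl](2-bromo-4,5-dimethoxyphenyl)methanolate (racemic) | COc1cc(Br)c(cc1OC)C(O[Li])c1ccc(OCc2ccccc2)c(OCc2ccccc2)c1 | intermediate
10 | 1-{[3,4-bis(benzyloxy)phenyl](methoxy)methyl}-2-bromo-4,5-dimethoxybenzene (racemic) | COc1cc(Br)c(cc1OC)C(OC)c1ccc(OCc2ccccc2)c(OCc2ccccc2)c1 | intermediate
11 | (2-{[3,4-bis(benzyloxy)phenyl](methoxy)methyl}-4,5-dimethoxyphenyl)lithium | COc1cc([Li])c(cc1OC)C(OC)c1ccc(OCc2ccccc2)c(OCc2ccccc2)c1 | intermediate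
12 | (2-{[3,4-bis(benzyloxy)phenyl](methoxy)methyl}-4,5-dimethoxyphenyl)magnesium bromide | COc1cc([Mg]Br)c(cc1OC)C(OC)c1ccc(OCc2ccccc2)c(OCc2ccccc2)c1 | intermediate
13 | bromomagnesium enolate of the ring-opened malonate (R at the CH that bears CH2OBn) | COC(=O)C(=C(OC)O[Mg]Br)[C@H](COCc1ccccc1)Cc1cc(OC)c(OC)cc1C(OC)c1ccc(OCc2ccccc2)c(OCc2ccccc2)c1 | intermediate
14 | dimethyl (1S,3R)-1-[3,4-bis(benzyloxy)phenyl]-3-[(benzyloxy)methyl]-6,7-dimethoxy-3,4-dihydronaphthalene-2,2(1H)-dicarboxylate | COc1cc2c(cc1OC)[C@H](c1ccc(OCc3ccccc3)c(OCc3ccccc3)c1)C(C(=O)OC)(C(=O)OC)[C@H](COCc1ccccc1)C2 | intermediate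
15 | methyl (1S,3R)-1-[3,4-bis(benzyloxy)phenyl]-3-[(benzyloxy)methyl]-6,7-dimethoxy-1,2,3,4-tetrahydronaphthalene-2-carboxylate (C2 epimer mixture) | COc1cc2c(cc1OC)[C@H](c1ccc(OCc3ccccc3)c(OCc3ccccc3)c1)C(C(=O)OC)[C@H](COCc1ccccc1)C2 | intermediate
16 | methyl (1S,2R,3R)-1-[3,4-bis(benzyloxy)phenyl]-3-[(benzyloxy)methyl]-6,7-dimethoxy-1,2,3,4-tetrahydronaphthalene-2-carboxylate | COc1cc2c(cc1OC)[C@H](c1ccc(OCc3ccccc3)c(OCc3ccccc3)c1)[C@@H](C(=O)OC)[C@H](COCc1ccccc1)C2 | intermediate
17 | {(1S,2R,3R)-1-[3,4-bis(benzyloxy)phenyl]-3-[(benzyloxy)methyl]-6,7-dimethoxy-1,2,3,4-tetrahydronaphthalen-2-yl}methanol | COc1cc2c(cc1OC)[C@H](c1ccc(OCc3ccccc3)c(OCc3ccccc3)c1)[C@@H](CO)[C@H](COCc1ccccc1)C2 | intermediate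
18 | 4-[(1S,2R,3R)-2,3-bis(hydroxymethyl)-6,7-dimethoxy-1,2,3,4-tetrahydronaphthalen-1-yl]benzene-1,2-diol | COc1cc2c(cc1OC)[C@H](c1ccc(O)c(O)c1)[C@@H](CO)[C@H](CO)C2 | target

**Total step count:** 8. **Longest linear sequence:** 7 (steps 1, 2, 4, 5, 6, 7, 8).

**Steps most likely to fail**

1. **Step 4.**
   - Risks:
     - The hindered aryl metal may open the monocyclic diester sluggishly.
     - It may add to an ester carbonyl or to the substituted ring carbon instead.
     - The ether may ionise too early.
     - Facial selectivity at C1 in the ring closure may be poor.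
   - Fallback (known chemistry only): it sets out from 5 and comes back at 18.
     - 3,4-Dimethoxyphenylmagnesium bromide with catalytic CuI opens 5 to the open-chain malonate F1.
     - Hydrogenolysis of its benzyl ether and acid-catalysed lactonisation give the lactone ester F2.
     - Krapcho dealkoxycarbonylation gives the β-benzyl butyrolactone F3.
     - Its lithium enolate (LDA, −78 °C) adds to 3,4-bis(benzyloxy)benzaldehyde anti to the benzyl group to give the trans aldol F4.
     - TFA in CH2Cl2 ionises the carbinol, and ring A closes ring B by Friedel–Crafts alkylation para to a methoxy group. This gives the all-trans, trans-fused lactone F5.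
     - LiAlH4 gives the dibenzyl diol F6, and hydrogenolysis gives 18.

2. **Step 6.**
   - Risk: the thermodynamic bias between equatorial and axial ester may be too small, so the equilibration stops short of one isomer.
   - Fallback: it sets out from 15 and comes back at 17.
     - The ratio-limited equilibration is replaced by a dynamic kinetic reduction with NaBH4 and NaOMe in refluxing THF–MeOH.
     - The epimers interconvert through the enolate while the less hindered equatorial ester is reduced faster.
     - The reduction drains the mixture towards 17, and no compound outside the list is made (F0).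

3. **Step 5.**
   - Risks: chloride may demethylate the crowded quaternary malonate only slowly, and the C1–C2 bond may undergo heterolysis at the temperature required.
   - Fallback: it sets out from 14 and comes back at 15.
     - Saponification (KOH, aqueous ethylene glycol, heat) gives the malonic acid F7.
     - Thermal decarboxylation in refluxing pyridine gives the monoacid F8.
     - MeI with K2CO3 in DMF re-esterifies it to 15.

**Further compounds**
F1 | step 4 | dimethyl 2-[(2R)-1-(benzyloxy)-3-(3,4-dimethoxyphenyl)propan-2-yl]propanedioate | COC(=O)C(C(=O)OC)[C@H](COCc1ccccc1)Cc1ccc(OC)c(OC)c1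
F2 | step 4 | methyl (4R)-4-[(3,4-dimethoxyphenyl)methyl]-2-oxooxolane-3-carboxylate (C3 epimers) | COC(=O)C1C(=O)OC[C@@H]1Cc2ccc(OC)c(OC)c2
F3 | step 4 | (4R)-4-[(3,4-dimethoxyphenyl)methyl]oxolan-2-one | O=C1C[C@@H](Cc2ccc(OC)c(OC)c2)CO1
F4 | step 4 | (3S,4R)-3-{[3,4-bis(benzyloxy)phenyl](hydroxy)methyl}-4-[(3,4-dimethoxyphenyl)methyl]oxolan-2-one (carbinol epimers) | O=C1OC[C@H](Cc2ccc(OC)c(OC)c2)[C@H]1C(O)c1ccc(OCc2ccccc2)c(OCc2ccccc2)c1
F5 | step 4 | trans-fused γ-lactone of (1S,2R,3R)-1-[3,4-bis(benzyloxy)phenyl]-3-(hydroxymethyl)-6,7-dimethoxy-1,2,3,4-tetrahydronaphthalene-2-carboxylic acid | COc1cc2c(cc1OC)[C@H](c1ccc(OCc3ccccc3)c(OCc3ccccc3)c1)[C@H]1C(=O)OC[C@@H]1C2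
F6 | step 4 | {(1S,2R,3R)-1-[3,4-bis(benzyloxy)phenyl]-6,7-dimethoxy-1,2,3,4-tetrahydronaphthalene-2,3-diyl}dimethanol | COc1cc2c(cc1OC)[C@H](c1ccc(OCc3ccccc3)c(OCc3ccccc3)c1)[C@@H](CO)[C@H](CO)C2
F7 | step 5 | (1S,3R)-1-[3,4-bis(benzyloxy)phenyl]-3-[(benzyloxy)methyl]-6,7-dimethoxy-3,4-dihydronaphthalene-2,2(1H)-dicarboxylic acid | COc1cc2c(cc1OC)[C@H](c1ccc(OCc3ccccc3)c(OCc3ccccc3)c1)C(C(=O)O)(C(=O)O)[C@H](COCc1ccccc1)C2
F8 | step 5 | (1S,3R)-1-[3,4-bis(benzyloxy)phenyl]-3-[(benzyloxy)methyl]-6,7-dimethoxy-1,2,3,4-tetrahydronaphthalene-2-carboxylic acid (C2 epimers) | COc1cc2c(cc1OC)[C@H](c1ccc(OCc3ccccc3)c(OCc3ccccc3)c1)C(C(=O)O)[C@H](COCc1ccccc1)C2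
F0 | step 6 | none | none
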